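The lactone of the target is the chain C9 (OCH2)–C8–C8'–C9' (C=O), closed through oxygen. Ring A benzyl sits on C8 and ring B benzyl on C8'. This dibenzyl-substituted four-carbon unit is disconnected to a 2-alkyn-1-ol whose two alkyne carbons accept a benzyl nucleophile and CO2. The butynol that already carries the ring B arm reacts as its magnesium alkoxide with the ring A benzyl Grignard reagent in an anti carbomagnesiation. Carboxylation and acid then give the butenolide. One flask forms C7–C8, C8'–C9', O–C9' and the ring, and each arm is placed unambiguously. Ligand-controlled hydride delivery to C8, equilibration at C8' and hydrogenolysis complete the synthesis.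

Key step: step 8

Assumption: the sense of induction of the bisphosphine on this butenolide cannot be assigned in advance. (S)-DTBM-SEGPHOS is written, and the equally available (R)-ligand is used if a trial run shows that it is the one giving 8R.
Locants: C7 and C7' are the benzylic CH2 groups of the ring A arm and the ring B arm.

Step 1
Reactants: 1 5-hydroxyvanillin (3,4-dihydroxy-5-methoxybenzaldehyde)
Product: 2 3,4-bis(benzyloxy)-5-methoxybenzaldehyde
Conditions: BnBr (2.3 equiv), K2CO3 (3 equiv), DMF, 60 °C
Reagents that add atoms: benzyl bromide, BrCc1ccccc1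
Why: Williamson ether synthesis, in which K2CO3 ionises both catechol hydroxyls, the phenoxides displace bromide, and the aldehyde and methyl ether are untouched.

Step 2
Reactants: 2 3,4-bis(benzyloxy)-5-methoxybenzaldehyde
Product: 3 [3,4-bis(benzyloxy)-5-methoxyphenyl]methanol
Conditions: NaBH4, MeOH–THF, 0 °C
Reagents that add atoms: none
Why: Borohydride reduction of an aromatic aldehyde, to which the aryl ethers are inert.

Step 3
Reactants: 3 [3,4-bis(benzyloxy)-5-methoxyphenyl]methanol
Product: 4 1,2-bis(benzyloxy)-5-(bromomethyl)-3-methoxybenzene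
Conditions: PBr3 (0.4 equiv), CH2Cl2, 0 °C; used crude
Reagents that add atoms: phosphorus tribromide, BrP(Br)Br
Why: Bromodehydroxylation of a benzylic alcohol through its phosphite ester (SN2 by bromide), which is fast at 0 °C on this electron-rich ring and mild enough for the benzyl ethers.

Step 4
Reactants: 4 1,2-bis(benzyloxy)-5-(bromomethyl)-3-methoxybenzene; 5 propargyl alcohol
Product: 7 4-[3,4-bis(benzyloxy)-5-methoxyphenyl]but-2-yn-1-ol, via dimagnesium propargyl alkoxide 6 (not isolated)
Conditions: 5 (1.3 equiv), EtMgBr (2.6 equiv), THF, 0 °C → rt; CuI (10 mol%), 4, 50 °C; 1 M HCl, 0 °C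
Reagents that add atoms: none
Why: Copper-catalysed alkylation of an alkynyl Grignard reagent with a benzylic halide, in which EtMgBr masks the hydroxyl as a poorly nucleophilic magnesium alkoxide and metalates the alkyne terminus, so only C–C coupling occurs and the carbonate-free medium should not isomerise the skipped aryl alkyne to an allene.

Step 5
Reactants: 8 O-benzylvanillin (4-(benzyloxy)-3-methoxybenzaldehyde, commercial)
Product: 9 [4-(benzyloxy)-3-methoxyphenyl]methanol
Conditions: NaBH4, MeOH–THF, 0 °C
Reagents that add atoms: none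
Why: Borohydride reduction of an aromatic aldehyde, with no other reducible group present.

Step 6
Reactants: 9 [4-(benzyloxy)-3-methoxyphenyl]methanol
Product: 10 1-(benzyloxy)-4-(chloromethyl)-2-methoxybenzene
Conditions: SOCl2 (1.2 equiv), CH2Cl2, 0 °C → rt; evaporation, recrystallisation
Reagents that add atoms: thionyl chloride, O=S(Cl)Cl
Why: Chlorodehydroxylation through the chlorosulfite, whose by-products are gases, so the chloride is obtained dry and acid-free as magnesium insertion requires.

Step 7
Reactants: 10 1-(benzyloxy)-4-(chloromethyl)-2-methoxybenzene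
Product: 11 4-(benzyloxy)-3-methoxybenzylmagnesium chloride (titrated solution, used at once)
Conditions: Mg turnings (3 equiv, trace I2), 2-MeTHF, 0 °C, slow addition, high dilution
Reagents that add atoms: magnesium, [Mg]
Why: Grignard reagent formation by magnesium insertion into a benzylic C–Cl bond, in which the chloride rather than the bromide, excess metal surface, dilution, low temperature and 2-MeTHF all hold back Wurtz-type dimerisation and the aryl ethers are inert.

Step 8
Reactants: 7 4-[3,4-bis(benzyloxy)-5-methoxyphenyl]but-2-yn-1-ol; 11 4-(benzyloxy)-3-methoxybenzylmagnesium chloride; 12 carbon dioxide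
Product: 16 3-[3,4-bis(benzyloxy)-5-methoxybenzyl]-4-[4-(benzyloxy)-3-methoxybenzyl]furan-2(5H)-one, via chloromagnesium alkoxide 13 (not isolated), via oxamagnesacycle 14 (not isolated), via (Z)-hydroxy acid 15 (not isolated)
Conditions: 7, MeMgCl (1.0 equiv), toluene–2-MeTHF, −20 °C; CuI (10 mol%), 11 (2 equiv), −20 °C → rt; dry CO2 gas, −20 °C → rt; 2 M HCl, rt; NaHCO3 wash
Reagents that add atoms: none
Why: MeMgCl first turns 7 into alkoxide 13 so that no 11 is spent as a base; the benzylcopper–magnesium species from 11 and CuI then attacks the alkyne carbon next to the carbinol (C8) on the side opposite the alkoxide-bound magnesium, which ends on C8' inside the five-membered oxamagnesacycle 14. The closest known reaction type is the hydroxyl-directed anti-carbomagnesiation of 2-alkyn-1-ols with carboxylative trapping to butenolides, in which benzylic Grignard reagents are among the reactive partners. CO2 inserts into the C8'–Mg bond with retention of alkene geometry, so acidification gives 15 with CH2OH and CO2H on the same side, and the ring closes by 5-exo-trig attack of the hydroxyl oxygen on the carboxyl carbon with loss of water. No stereocentre is formed; the only stereochemical element is the Z alkene geometry, which the chelate fixes. The step needs regioselectivity (benzyl to C8, metal to C8') and anti addition, both secured by the O–Mg tether, and addition must outrun deprotonation of the benzylic-propargylic C7' methylene, which is kinetically slow for Grignard reagents at or below room temperature in a toluene-rich medium. Because each arm comes from its own component, the two similar benzyl groups never have to be distinguished on a common intermediate, and the arylacetic acid from surplus 11 is removed by the NaHCO3 wash since 16 is neutral.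

Step 9
Reactants: 16 3-[3,4-bis(benzyloxy)-5-methoxybenzyl]-4-[4-(benzyloxy)-3-methoxybenzyl]furan-2(5H)-one
Product: 17 (4R)-3-[3,4-bis(benzyloxy)-5-methoxybenzyl]-4-[4-(benzyloxy)-3-methoxybenzyl]dihydrofuran-2(3H)-one, mixture of C3 (C8') epimers
Conditions: Cu(OAc)2·H2O (5 mol%), (S)-DTBM-SEGPHOS (5.5 mol%), (EtO)2MeSiH (3 equiv), t-BuOH (3 equiv), toluene, rt → 40 °C; aq NH4F
Reagents that add atoms: none
Why: Proposed new method: the bisphosphine-ligated copper hydride formed from Cu(OAc)2 and the silane should add hydride to C8 of the planar butenolide on the face left open by the ligand, t-BuOH protonates the copper enolate at C8' and releases copper tert-butoxide, and the silane converts this back into the hydride; the closest known reaction type is the asymmetric CuH conjugate reduction of butenolides and related unsaturated lactones that carry only a β-substituent, and the new element is the extra α-benzyl group that makes the alkene tetrasubstituted, which is why the most active ligand class, a small silane and a proton shuttle are chosen; C8 is set as R by the ligand, C8' is left for step 10, and the alkoxide-free catalyst preparation avoids dienolate formation at the acidic C7 and C7' methylenes.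

Step 10
Reactants: 17 (4R)-lactone, mixture of C8' epimers
Product: 18 (3R,4R)-3-[3,4-bis(benzyloxy)-5-methoxybenzyl]-4-[4-(benzyloxy)-3-methoxybenzyl]dihydrofuran-2(3H)-one (trans)
Conditions: NaOMe (0.3 equiv), MeOH–THF, 50 °C; then 1 M HCl
Reagents that add atoms: none
Why: Thermodynamic epimerisation through the lactone enolate, in which only C8' is enolisable, so C8 keeps its R configuration and drives the C8' benzyl group to the opposite face (trans, 8'R), and the acid quench recloses any hydroxy ester formed by methanolysis.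

Step 11
Reactants: 18 (3R,4R)-tris(benzyl ether)
Product: 19 (−)-thujaplicatin, (3R,4R)-3-(3,4-dihydroxy-5-methoxybenzyl)-4-(4-hydroxy-3-methoxybenzyl)dihydrofuran-2(3H)-one
Conditions: H2 (1 atm), 10% Pd/C, EtOAc–EtOH, rt; work-up under argon
Reagents that add atoms: none
Why: Catalytic hydrogenolysis of three aryl benzyl ethers under neutral conditions, which leaves the lactone, the methyl ethers and both stereocentres unchanged.

Compound list
1 | 5-hydroxyvanillin (3,4-dihydroxy-5-methoxybenzaldehyde) | COc1cc(C=O)cc(O)c1O | starting material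
2 | 3,4-bis(benzyloxy)-5-methoxybenzaldehyde | COc1cc(C=O)cc(OCc2ccccc2)c1OCc1ccccc1 | intermediate
3 | [3,4-bis(benzyloxy)-5-methoxyphenyl]methanol | COc1cc(CO)cc(OCc2ccccc2)c1OCc1ccccc1 | intermediate
4 | 1,2-bis(benzyloxy)-5-(bromomethyl)-3-methoxybenzene | COc1cc(CBr)cc(OCc2ccccc2)c1OCc1ccccc1 | intermediate
5 | propargyl alcohol (prop-2-yn-1-ol) | C#CCO | starting material
6 | bromomagnesium 3-(bromomagnesio)prop-2-yn-1-olate | Br[Mg]OCC#C[Mg]Br | intermediate
7 | 4-[3,4-bis(benzyloxy)-5-methoxyphenyl]but-2-yn-1-ol | OCC#CCc1cc(OCc2ccccc2)c(OCc2ccccc2)c(OC)c1 | intermediate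
8 | O-benzylvanillin (4-(benzyloxy)-3-methoxybenzaldehyde) | COc1cc(C=O)ccc1OCc1ccccc1 | starting material
9 | [4-(benzyloxy)-3-methoxyphenyl]methanol | COc1cc(CO)ccc1OCc1ccccc1 | intermediate
10 | 1-(benzyloxy)-4-(chloromethyl)-2-methoxybenzene | COc1cc(CCl)ccc1OCc1ccccc1 | intermediate
11 | 4-(benzyloxy)-3-methoxybenzylmagnesium chloride | COc1cc(C[Mg]Cl)ccc1OCc1ccccc1 | intermediate
12 | carbon dioxide | O=C=O | starting material
13 | chloromagnesium 4-[3,4-bis(benzyloxy)-5-methoxyphenyl]but-2-yn-1-olate | Cl[Mg]OCC#CCc1cc(OCc2ccccc2)c(OCc2ccccc2)c(OC)c1 | intermediate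
14 | 3-[3,4-bis(benzyloxy)-5-methoxybenzyl]-4-[4-(benzyloxy)-3-methoxybenzyl]-2,5-dihydro-1,2-oxamagnesole | COc1cc(CC2=C(Cc3cc(OCc4ccccc4)c(OCc4ccccc4)c(OC)c3)[Mg]OC2)ccc1OCc1ccccc1 | intermediate
15 | (Z)-2-[3,4-bis(benzyloxy)-5-methoxybenzyl]-3-[4-(benzyloxy)-3-methoxybenzyl]-4-hydroxybut-2-enoic acid | COc1cc(C/C(CO)=C(\Cc2cc(OCc3ccccc3)c(OCc3ccccc3)c(OC)c2)C(=O)O)ccc1OCc1ccccc1 | intermediate
16 | 3-[3,4-bis(benzyloxy)-5-methoxybenzyl]-4-[4-(benzyloxy)-3-methoxybenzyl]furan-2(5H)-one | COc1cc(CC2=C(Cc3cc(OCc4ccccc4)c(OCc4ccccc4)c(OC)c3)C(=O)OC2)ccc1OCc1ccccc1 | intermediate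
17 | (4R)-3-[3,4-bis(benzyloxy)-5-methoxybenzyl]-4-[4-(benzyloxy)-3-methoxybenzyl]dihydrofuran-2(3H)-one, C3 epimers | COc1cc(C[C@H]2COC(=O)C2Cc2cc(OCc3ccccc3)c(OCc3ccccc3)c(OC)c2)ccc1OCc1ccccc1 | intermediate
18 | (3R,4R)-3-[3,4-bis(benzyloxy)-5-methoxybenzyl]-4-[4-(benzyloxy)-3-methoxybenzyl]dihydrofuran-2(3H)-one | COc1cc(C[C@H]2COC(=O)[C@@H]2Cc2cc(OCc3ccccc3)c(OCc3ccccc3)c(OC)c2)ccc1OCc1ccccc1 | intermediate
19 | (−)-thujaplicatin, (3R,4R)-3-(3,4-dihydroxy-5-methoxybenzyl)-4-(4-hydroxy-3-methoxybenzyl)dihydrofuran-2(3H)-one | COc1cc(C[C@H]2COC(=O)[C@@H]2Cc2cc(O)c(O)c(OC)c2)ccc1O | target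

Total step count: 11. Longest linear sequence: 8 steps (steps 1–4 and 8–11, from 5-hydroxyvanillin).

Steps most likely to fail

1. Step 9 (bears the label).
- What may go wrong: hydride transfer to the fully substituted alkene may stall, or the catalyst may distinguish the two faces poorly.
- Fallback with known chemistry, setting out from 16 and returning at 18:
  - Conjugate reduction of 16 with NaBH4 and NiCl2·6H2O in MeOH–THF at 0 °C should give the racemic cis lactone F1.
  - NaOMe in MeOH equilibrates it to the racemic trans lactone F2.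
  - AlMe3-mediated aminolysis with (R)-1-phenylethylamine opens F2 to the (2R,3R)-hydroxy amide F3 and the (2S,3S)-hydroxy amide F4, which are separated by chromatography or crystallisation.
  - Hydroxyl-assisted hydrolysis of F3 in 1 M H2SO4–dioxane at 90 °C recloses the ring to 18 as a single enantiomer.

2. Step 8 (key step).
- What may go wrong: proton abstraction at C7' followed by propargyl–allene isomerisation, oxidative dimerisation of the benzylcopper species, or sluggish addition to the internal alkyne.
- Fallback, setting out from 10 and 4 and returning at 16: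
  - Zinc dust with LiCl in THF converts 10 into the ring A benzylzinc chloride F5.
  - A site-selective Negishi coupling of F5 with commercial 3,4-dibromofuran-2(5H)-one (O=C1OCC(Br)=C1Br) under Pd(PPh3)4 takes place at the more electrophilic C4–Br bond and gives the 3-bromo-4-benzylbutenolide F6.
  - A second Negishi coupling of F6 with the ring B benzylzinc bromide F7 (from 4, Zn and LiCl) under Pd(OAc)2/SPhos installs the C3 arm and gives 16.

3. Step 7.
- What may go wrong: Wurtz-type homocoupling of the electron-rich benzylic chloride at the metal surface, which lowers the titre of the reagent.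
- Fallback, setting out from 10 and returning at 11:
  - Displacement of chloride with Bu3SnLi (from Bu3SnH and LDA, THF, −78 °C) gives the benzylstannane F8.
  - Tin–lithium exchange with n-BuLi at −78 °C gives the benzyllithium F9 with no alkyl halide present.
  - Transmetalation with anhydrous MgCl2 in THF gives 11.

Further compounds
F1 | step 9 | rac-cis-3-[3,4-bis(benzyloxy)-5-methoxybenzyl]-4-[4-(benzyloxy)-3-methoxybenzyl]dihydrofuran-2(3H)-one, (3S,4R) and (3R,4S) | COc1cc(C[C@H]2COC(=O)[C@H]2Cc2cc(OCc3ccccc3)c(OCc3ccccc3)c(OC)c2)ccc1OCc1ccccc1.COc1cc(C[C@@H]2COC(=O)[C@@H]2Cc2cc(OCc3ccccc3)c(OCc3ccccc3)c(OC)c2)ccc1OCc1ccccc1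
F2 | step 9 | rac-trans-3-[3,4-bis(benzyloxy)-5-methoxybenzyl]-4-[4-(benzyloxy)-3-methoxybenzyl]dihydrofuran-2(3H)-one, (3R,4R) and (3S,4S) | COc1cc(C[C@H]2COC(=O)[C@@H]2Cc2cc(OCc3ccccc3)c(OCc3ccccc3)c(OC)c2)ccc1OCc1ccccc1.COc1cc(C[C@@H]2COC(=O)[C@H]2Cc2cc(OCc3ccccc3)c(OCc3ccccc3)c(OC)c2)ccc1OCc1ccccc1
F3 | step 9 | (2R,3R)-2-[3,4-bis(benzyloxy)-5-methoxybenzyl]-3-[4-(benzyloxy)-3-methoxybenzyl]-4-hydroxy-N-[(R)-1-phenylethyl]butanamide | COc1cc(C[C@@H](CO)[C@@H](Cc2cc(OCc3ccccc3)c(OCc3ccccc3)c(OC)c2)C(=O)N[C@H](C)c2ccccc2)ccc1OCc1ccccc1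
F4 | step 9 | (2S,3S)-2-[3,4-bis(benzyloxy)-5-methoxybenzyl]-3-[4-(benzyloxy)-3-methoxybenzyl]-4-hydroxy-N-[(R)-1-phenylethyl]butanamide | COc1cc(C[C@H](CO)[C@H](Cc2cc(OCc3ccccc3)c(OCc3ccccc3)c(OC)c2)C(=O)N[C@H](C)c2ccccc2)ccc1OCc1ccccc1
F5 | step 8 | 4-(benzyloxy)-3-methoxybenzylzinc chloride | COc1cc(C[Zn]Cl)ccc1OCc1ccccc1
F6 | step 8 | 4-[4-(benzyloxy)-3-methoxybenzyl]-3-bromofuran-2(5H)-one | COc1cc(CC2=C(Br)C(=O)OC2)ccc1OCc1ccccc1
F7 | step 8 | 3,4-bis(benzyloxy)-5-methoxybenzylzinc bromide | COc1cc(C[Zn]Br)cc(OCc2ccccc2)c1OCc1ccccc1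
F8 | step 7 | tributyl[4-(benzyloxy)-3-methoxybenzyl]stannane | CCCC[Sn](CCCC)(CCCC)Cc1ccc(OCc2ccccc2)c(OC)c1
F9 | step 7 | 4-(benzyloxy)-3-methoxybenzyllithium | [Li]Cc1ccc(OCc2ccccc2)c(OC)c1
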